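**Retrosynthetic overview**
1. In the ring C3a–C4=C5(OMe)–C6(=O)–C7–C7a (benzofuran numbering), C5 is a single carbon between C4 and the C6 carbonyl. Excising it leaves the cis-fused cyclopenta[b]furan-5-one 17 (a 2-oxabicyclo[3.3.0]octan-7-one). Hence 24 ⇐ 2-methoxyenone end game ⇐ C5=C6 enol silane 20 ⇐ 17 + TMSCHN2 (one-carbon ring expansion).
2. 17 ⇐ lactol 14: the cyclopentanone is closed by aldol condensation (C7–C7a), and the tetrahydrofuran recloses by oxa-Michael addition (O1–C7a).
3. Quaternary C3a ⇐ two α-alkylations of cis-lactone 8: the acetonyl arm first (allyl, Wacker, ketal), then allyl anti to the methyl and aryl groups.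
4. 8 ⇐ veratraldehyde 1 by catalytic enantioselective (Z)-crotylboration (sets C2 and C3), hydroboration and oxidative lactonisation.
5. Ring order: γ-lactone (future tetrahydrofuran), then cyclopentanone, then the six-membered ring by expansion.

Key step: step 10

Remark: the (S)-antipode of the TRIP phosphoric acid is assumed to direct crotyl transfer to the Si face of 1 (1S carbinol); if the opposite sense is found, the (R)-catalyst is used. Centres that are erased later (lactol carbon of 7, 14, 15; C5 of 19; epoxide carbons of 22; C4/C5 of 23) are left unassigned.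

Step 1
Reactants: 1 3,4-dimethoxybenzaldehyde; 2 (Z)-crotylboronic acid pinacol ester
Product: 4 (1S,2R)-1-(3,4-dimethoxyphenyl)-2-methylbut-3-en-1-ol, via homoallyl pinacol borate 3 (not isolated)
Conditions: (S)-TRIP phosphoric acid (5 mol%), toluene, −30 °C; aqueous work-up
Reagents that add atoms: (Z)-crotylboronic acid pinacol ester (2), C/C=C\CB1OC(C)(C)C(C)(C)O1
Why: Chiral-phosphoric-acid-catalysed crotylboration of an aryl aldehyde, in which the closed chair (Zimmerman–Traxler) transition state turns the Z geometry of 2 into the syn relationship that becomes the cis C2-aryl/C3-methyl pair, while the catalyst selects the Si face of the aldehyde to set 1S.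

Step 2
Reactants: 4 (1S,2R)-1-(3,4-dimethoxyphenyl)-2-methylbut-3-en-1-ol
Product: 6 (1S,2R)-1-(3,4-dimethoxyphenyl)-2-methylbutane-1,4-diol, via B-alkyl-9-BBN adduct 5 (not isolated)
Conditions: 9-BBN (2.5 equiv), THF, 0 → 23 °C; then aq. NaOH, 30% H2O2, 0 → 23 °C
Reagents that add atoms: hydrogen peroxide, OO
Why: Anti-Markovnikov hydroboration of the terminal vinyl group by the bulky borane, then oxidation of the C–B bond with retention; no stereocentre is touched.

Step 3
Reactants: 6 (1S,2R)-1-(3,4-dimethoxyphenyl)-2-methylbutane-1,4-diol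
Product: 8 (4R,5S)-5-(3,4-dimethoxyphenyl)-4-methyldihydrofuran-2(3H)-one, via lactol 7 (not isolated)
Conditions: TEMPO (0.2 equiv), PhI(OAc)2 (2.5 equiv), CH2Cl2, 23 °C
Reagents that add atoms: none
Why: Oxoammonium (TEMPO) oxidation is selective for the primary alcohol, the aldehyde is trapped by the benzylic hydroxyl as lactol 7 and oxidised on to the γ-lactone (oxidative lactonisation of a 1,4-diol), so both stereocentres are carried unchanged into the cis-β-methyl-γ-aryl lactone.

Step 4
Reactants: 8 (4R,5S)-5-(3,4-dimethoxyphenyl)-4-methyldihydrofuran-2(3H)-one; 9 allyl bromide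
Product: 10 (3R,4R,5S)-3-allyl-5-(3,4-dimethoxyphenyl)-4-methyldihydrofuran-2(3H)-one
Conditions: LDA (1.1 equiv), THF, −78 °C; allyl bromide, −78 → −40 °C
Reagents that add atoms: allyl bromide (9), C=CCBr
Why: Kinetic lactone enolate alkylation (SN2 on allyl bromide) trans to the C4 methyl group; the new C3 centre is provisional because it is planarised again in step 7.

Step 5
Reactants: 10 (3R,4R,5S)-3-allyl-5-(3,4-dimethoxyphenyl)-4-methyldihydrofuran-2(3H)-one
Product: 11 (3R,4R,5S)-5-(3,4-dimethoxyphenyl)-4-methyl-3-(2-oxopropyl)dihydrofuran-2(3H)-one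
Conditions: PdCl2 (0.1 equiv), CuCl2 (0.2 equiv), O2 (1 atm), DMF–H2O (7:1), 23 °C
Reagents that add atoms: water, O
Why: Tsuji–Wacker oxidation of a terminal alkene (Markovnikov hydroxypalladation) gives the methyl ketone, turning the allyl group into the acetonyl arm that will supply C4, C6 and C7.

Step 6
Reactants: 11 (3R,4R,5S)-5-(3,4-dimethoxyphenyl)-4-methyl-3-(2-oxopropyl)dihydrofuran-2(3H)-one
Product: 12 (3R,4R,5S)-5-(3,4-dimethoxyphenyl)-4-methyl-3-[(2-methyl-1,3-dioxolan-2-yl)methyl]dihydrofuran-2(3H)-one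
Conditions: 1,2-bis(trimethylsilyloxy)ethane (1.5 equiv), TMSOTf (5 mol%), CH2Cl2, −78 → −20 °C; pyridine quench
Reagents that add atoms: 1,2-bis(trimethylsilyloxy)ethane, C[Si](C)(C)OCCO[Si](C)(C)C
Why: Aprotic low-temperature ketalisation (silyl-triflate-catalysed, Noyori type) masks the ketone against the coming enolate and hydride steps without exposing the acid-labile cis benzylic lactone C–O bond to hot protic acid.

Step 7
Reactants: 12 (3R,4R,5S)-5-(3,4-dimethoxyphenyl)-4-methyl-3-[(2-methyl-1,3-dioxolan-2-yl)methyl]dihydrofuran-2(3H)-one; 9 allyl bromide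
Product: 13 (3S,4R,5S)-3-allyl-5-(3,4-dimethoxyphenyl)-4-methyl-3-[(2-methyl-1,3-dioxolan-2-yl)methyl]dihydrofuran-2(3H)-one
Conditions: LDA (1.3 equiv), THF–DMPU, −78 °C; allyl bromide (2 equiv), −78 → −30 °C
Reagents that add atoms: allyl bromide (9), C=CCBr
Why: This second lactone enolate alkylation creates the quaternary carbon (future C3a), because the planar enolate is attacked by allyl bromide on the face opposite the cis C4-methyl/C5-aryl pair, so the allyl group ends up trans and the dioxolanylmethyl arm cis to the methyl group, as the target requires.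

Step 8
Reactants: 13 (3S,4R,5S)-3-allyl-5-(3,4-dimethoxyphenyl)-4-methyl-3-[(2-methyl-1,3-dioxolan-2-yl)methyl]dihydrofuran-2(3H)-one
Product: 14 (3S,4R,5S)-3-allyl-5-(3,4-dimethoxyphenyl)-4-methyl-3-[(2-methyl-1,3-dioxolan-2-yl)methyl]tetrahydrofuran-2-ol
Conditions: DIBAL-H (1.2 equiv), CH2Cl2, −78 °C; Rochelle salt work-up
Reagents that add atoms: none
Why: Low-temperature DIBAL-H reduction of the hindered α-quaternary lactone stops at the tetrahedral aluminium hemiacetal and gives the lactol on work-up, while ketal, alkene and aryl ethers are inert.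

Step 9
Reactants: 14 (3S,4R,5S)-3-allyl-5-(3,4-dimethoxyphenyl)-4-methyl-3-[(2-methyl-1,3-dioxolan-2-yl)methyl]tetrahydrofuran-2-ol
Product: 17 (2S,3R,3aS,6aS)-3a-allyl-2-(3,4-dimethoxyphenyl)-3-methylhexahydro-2H-cyclopenta[b]furan-5-one, via keto lactol 15 (not isolated), via hydroxy cyclopentenone 16 (not isolated)
Conditions: 1 M aq. HCl, THF, 0 → 23 °C; extractive work-up; then KOH (0.5 equiv), MeOH, 23 °C
Reagents that add atoms: water, O
Why: Ketal hydrolysis reveals a γ-keto aldehyde (masked as lactol 15) that should undergo the classical base-mediated intramolecular aldol condensation to the 4,4-disubstituted cyclopentenone 16 (C7–C7a bond; only the methyl enolate can cyclise, since the aldehyde has no α-hydrogen and the methylene enolate would close a three-membered ring), after which the freed benzylic alkoxide adds 5-exo-trig to the enone (oxa-Michael) and the five-five fusion allows only the cis junction, which fixes C6a (future C7a).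

Step 10
Reactants: 17 (2S,3R,3aS,6aS)-3a-allyl-2-(3,4-dimethoxyphenyl)-3-methylhexahydro-2H-cyclopenta[b]furan-5-one; 18 trimethylsilyldiazomethane
Product: 20 (2S,3R,3aS,7aS)-3a-allyl-2-(3,4-dimethoxyphenyl)-3-methyl-6-(trimethylsilyloxy)-2,3,3a,4,7,7a-hexahydrobenzofuran, via α-silyl ketone 19 (not isolated)
Conditions: TMSCHN2 (1.3 equiv), Sc(OTf)3 (10 mol%), toluene, −20 → 0 °C; filtration through Et3N-deactivated silica
Reagents that add atoms: trimethylsilyldiazomethane (18), C[Si](C)(C)C=[N+]=[N-]
Why: Sc(OTf)3 activates the C6 carbonyl of 17, the nucleophilic diazo carbon of 18 adds to it, and the resulting β-scandoxy diazonium collapses with loss of N2 and 1,2-shift of the C4–C6 bond onto the new carbon C5, which forms C4–C5 and C5–C6 and gives α-silyl ketone 19. A scandium-assisted 1,3-silyl shift from carbon to oxygen (Brook type) then gives the enol silane with the double bond fixed between C5 and C6; the closest known reaction type is the Lewis-acid-catalysed diazoalkane homologation of cycloalkanones (Tiffeneau–Demjanov type) with trimethylsilyldiazomethane, which is known to end at the enol silane under Sc(OTf)3. The six-membered carbocycle arises by ring enlargement of the cyclopentanone, not by a cyclisation, so no separate ring-closure mode is involved. No stereocentre is created in 20 (C5 of 19 is transient and becomes sp2), and C2, C3, C3a and C7a are not part of the migrating bond, so they are retained. The step needs migration of C4 and not of C7: the σ-withdrawing C7a–O1 bond β to C7 lowers the electron density of the C6–C7 bond and should make C7 the poorer migrating group, and the enol silane product no longer carries a ketone, so it cannot be homologated a second time. No free carbene is formed, so the allyl group and the arene are left alone, and low temperature with catalytic Lewis acid is chosen to avoid ionising the benzylic C2–O1 bond.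

Step 11
Reactants: 20 (2S,3R,3aS,7aS)-3a-allyl-2-(3,4-dimethoxyphenyl)-3-methyl-6-(trimethylsilyloxy)-2,3,3a,4,7,7a-hexahydrobenzofuran
Product: 21 (2S,3R,3aS,7aS)-3a-allyl-2-(3,4-dimethoxyphenyl)-3-methyl-3,3a,7,7a-tetrahydrobenzofuran-6(2H)-one
Conditions: Pd(OAc)2 (1.1 equiv), MeCN, 23 °C
Reagents that add atoms: none
Why: Saegusa–Ito oxidation, in which transmetalation of the regiodefined enol silane gives a C5-bound palladium enolate whose only β-hydrogens are on C4, so syn β-hydride elimination can only give the C4=C5 enone, while the monosubstituted allyl alkene is inert to Pd(OAc)2 in dry acetonitrile.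

Step 12
Reactants: 21 (2S,3R,3aS,7aS)-3a-allyl-2-(3,4-dimethoxyphenyl)-3-methyl-3,3a,7,7a-tetrahydrobenzofuran-6(2H)-one
Product: 22 4,5-epoxide of 21 (3a-allyl-2-(3,4-dimethoxyphenyl)-4,5-epoxy-3-methylhexahydrobenzofuran-6(2H)-one)
Conditions: 30% H2O2 (5 equiv), LiOH·H2O (0.2 equiv), MeOH, −20 → 0 °C
Reagents that add atoms: hydrogen peroxide, OO
Why: Weitz–Scheffer nucleophilic epoxidation (hydroperoxide adds to C4 and the enolate closes on oxygen) is selective for the electron-poor alkene over the allyl group, and it is run cold with substoichiometric hydroxide and excess peroxide so that the weakly basic hydroperoxide anion is the main base and enolisation toward C7 (β-elimination of O1) is held back; both epoxide diastereomers converge in step 13.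

Step 13
Reactants: 22 4,5-epoxide of 21
Product: 24 (2S,3R,3aR,7aS)-3a-allyl-2-(3,4-dimethoxyphenyl)-5-methoxy-3-methyl-3,3a,7,7a-tetrahydrobenzofuran-6(2H)-one, via hydroxy methoxy ketone 23 (not isolated)
Conditions: NaOMe (0.5 equiv), MeOH, 0 → 23 °C
Reagents that add atoms: methanol, CO
Why: Methoxide opens the α,β-epoxy ketone by SN2 attack at the carbonyl-activated C5 (C4 is neopentyl) and the resulting β-hydroxy-α-methoxy ketone 23 loses water by E1cB to the 2-methoxy enone (known conversion of epoxy ketones into diosphenol ethers), with no stereocentre of the target formed or touched, and any reversible opening of the C7a–O1 bond should reclose at C7a because the methoxy-bearing enone arm is the poorer acceptor.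

**Compound list**
1 | 3,4-dimethoxybenzaldehyde (veratraldehyde) | COc1ccc(C=O)cc1OC | starting material
2 | (Z)-crotylboronic acid pinacol ester | C/C=C\CB1OC(C)(C)C(C)(C)O1 | starting material
3 | 2-{[(1S,2R)-1-(3,4-dimethoxyphenyl)-2-methylbut-3-en-1-yl]oxy}-4,4,5,5-tetramethyl-1,3,2-dioxaborolane | CC1(C)OB(O[C@H](c2ccc(OC)c(OC)c2)[C@H](C)C=C)OC1(C)C | intermediate
4 | (1S,2R)-1-(3,4-dimethoxyphenyl)-2-methylbut-3-en-1-ol (syn) | O[C@H](c1ccc(OC)c(OC)c1)[C@H](C)C=C | intermediate
5 | (1S,2R)-4-(9-borabicyclo[3.3.1]nonan-9-yl)-1-(3,4-dimethoxyphenyl)-2-methylbutan-1-ol | O[C@H](c1ccc(OC)c(OC)c1)[C@H](C)CCB1C2CCCC1CCC2 | intermediate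
6 | (1S,2R)-1-(3,4-dimethoxyphenyl)-2-methylbutane-1,4-diol | O[C@H](c1ccc(OC)c(OC)c1)[C@H](C)CCO | intermediate
7 | (4R,5S)-5-(3,4-dimethoxyphenyl)-4-methyltetrahydrofuran-2-ol (anomers) | OC1O[C@H](c2ccc(OC)c(OC)c2)[C@H](C)C1 | intermediate
8 | (4R,5S)-5-(3,4-dimethoxyphenyl)-4-methyldihydrofuran-2(3H)-one (cis) | O=C1O[C@H](c2ccc(OC)c(OC)c2)[C@H](C)C1 | intermediate
9 | allyl bromide | C=CCBr | starting material
10 | (3R,4R,5S)-3-allyl-5-(3,4-dimethoxyphenyl)-4-methyldihydrofuran-2(3H)-one | C=CC[C@H]1C(=O)O[C@H](c2ccc(OC)c(OC)c2)[C@@H]1C | intermediate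
11 | (3R,4R,5S)-5-(3,4-dimethoxyphenyl)-4-methyl-3-(2-oxopropyl)dihydrofuran-2(3H)-one | CC(=O)C[C@H]1C(=O)O[C@H](c2ccc(OC)c(OC)c2)[C@@H]1C | intermediate
12 | (3R,4R,5S)-5-(3,4-dimethoxyphenyl)-4-methyl-3-[(2-methyl-1,3-dioxolan-2-yl)methyl]dihydrofuran-2(3H)-one | CC1(C[C@H]2C(=O)O[C@H](c3ccc(OC)c(OC)c3)[C@@H]2C)OCCO1 | intermediate
13 | (3S,4R,5S)-3-allyl-5-(3,4-dimethoxyphenyl)-4-methyl-3-[(2-methyl-1,3-dioxolan-2-yl)methyl]dihydrofuran-2(3H)-one (allyl trans to methyl) | C=CC[C@@]1(CC2(C)OCCO2)C(=O)O[C@H](c2ccc(OC)c(OC)c2)[C@@H]1C | intermediate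
14 | (3S,4R,5S)-3-allyl-5-(3,4-dimethoxyphenyl)-4-methyl-3-[(2-methyl-1,3-dioxolan-2-yl)methyl]tetrahydrofuran-2-ol (anomers) | C=CC[C@@]1(CC2(C)OCCO2)C(O)O[C@H](c2ccc(OC)c(OC)c2)[C@@H]1C | intermediate
15 | (3S,4R,5S)-3-allyl-5-(3,4-dimethoxyphenyl)-4-methyl-3-(2-oxopropyl)tetrahydrofuran-2-ol (anomers) | C=CC[C@@]1(CC(C)=O)C(O)O[C@H](c2ccc(OC)c(OC)c2)[C@@H]1C | intermediate
16 | (4R)-4-allyl-4-[(1S,2R)-1-(3,4-dimethoxyphenyl)-1-hydroxypropan-2-yl]cyclopent-2-en-1-one | C=CC[C@@]1(C=CC(=O)C1)[C@@H](C)[C@H](O)c1ccc(OC)c(OC)c1 | intermediate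
17 | (2S,3R,3aS,6aS)-3a-allyl-2-(3,4-dimethoxyphenyl)-3-methylhexahydro-2H-cyclopenta[b]furan-5-one (cis-fused) | C=CC[C@@]12CC(=O)C[C@@H]1O[C@H](c1ccc(OC)c(OC)c1)[C@@H]2C | intermediate
18 | trimethylsilyldiazomethane | C[Si](C)(C)C=[N+]=[N-] | starting material
19 | 3a-allyl-2-(3,4-dimethoxyphenyl)-3-methyl-5-(trimethylsilyl)hexahydrobenzofuran-6(2H)-one (ring configuration as in 17, C5 epimers) | C=CC[C@@]12CC([Si](C)(C)C)C(=O)C[C@@H]1O[C@H](c1ccc(OC)c(OC)c1)[C@@H]2C | intermediate
20 | (2S,3R,3aS,7aS)-3a-allyl-2-(3,4-dimethoxyphenyl)-3-methyl-6-(trimethylsilyloxy)-2,3,3a,4,7,7a-hexahydrobenzofuran | C=CC[C@@]12CC=C(O[Si](C)(C)C)C[C@@H]1O[C@H](c1ccc(OC)c(OC)c1)[C@@H]2C | intermediate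
21 | (2S,3R,3aS,7aS)-3a-allyl-2-(3,4-dimethoxyphenyl)-3-methyl-3,3a,7,7a-tetrahydrobenzofuran-6(2H)-one | C=CC[C@@]12C=CC(=O)C[C@@H]1O[C@H](c1ccc(OC)c(OC)c1)[C@@H]2C | intermediate
22 | 3a-allyl-2-(3,4-dimethoxyphenyl)-4,5-epoxy-3-methylhexahydrobenzofuran-6(2H)-one (ring configuration as in 21, epoxide face unassigned) | C=CC[C@@]12C3OC3C(=O)C[C@@H]1O[C@H](c1ccc(OC)c(OC)c1)[C@@H]2C | intermediate
23 | 3a-allyl-2-(3,4-dimethoxyphenyl)-4-hydroxy-5-methoxy-3-methylhexahydrobenzofuran-6(2H)-one (C4, C5 unassigned) | C=CC[C@@]12C(O)C(OC)C(=O)C[C@@H]1O[C@H](c1ccc(OC)c(OC)c1)[C@@H]2C | intermediate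
24 | (2S,3R,3aR,7aS)-3a-allyl-2-(3,4-dimethoxyphenyl)-5-methoxy-3-methyl-3,3a,7,7a-tetrahydrobenzofuran-6(2H)-one | C=CC[C@@]12C=C(OC)C(=O)C[C@@H]1O[C@H](c1ccc(OC)c(OC)c1)[C@@H]2C | target

**Step count**
Total: 13 steps. Longest linear sequence: 13 steps (from 1).

**Steps most likely to fail**

1. Step 10 (key step). What may go wrong: migration of the wrong ring bond (C7 instead of C4) in the diazonium intermediate, which would place the new carbon and the enol silane on the wrong side of the ketone; a second possibility is Lewis-acid ionisation of the benzylic C2–O1 bond with epimerisation at C2. Fallback (no ring expansion; the regiochemistry comes from a kinetic enolisation): the fallback sets out from lactone 8. Alkylation of its lithium enolate (LDA, THF–DMPU, −78 → −20 °C) with commercial 2-(2-bromoethyl)-2-methyl-1,3-dioxolane should give the dioxolanylethyl lactone F1. A second alkylation with allyl bromide 9, again anti to the methyl group, should give the quaternary lactone F2, and DIBAL-H at −78 °C the lactol F3. Aqueous HCl and then KOH in MeOH should lead through keto lactol F4 and the 4,4-disubstituted hydroxy cyclohexenone F5 (six-membered aldol condensation, then oxa-Michael closure) to the saturated cis-fused bicyclic ketone F6. Kinetic enolisation with LDA and TMSCl at −78 °C, which for β-alkoxy ketones takes place on the side remote from the oxygen-bearing carbon, should then give the C5=C6 enol silane 20, where the route is rejoined.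

2. Step 12. What may go wrong: base-triggered β-elimination of the ring oxygen (retro-oxa-Michael) to a symmetrical 4,4-disubstituted cyclohexadienone, whose reclosure on either enone arm would erode the configuration at C3a relative to C2 and C3. Fallback (the carbonyl is taken out of play during epoxidation): the fallback sets out from enone 21. Luche reduction (NaBH4, CeCl3·7H2O, MeOH, −78 °C) should give the allylic alcohol F7. Hydroxyl-directed epoxidation (VO(acac)2 cat., t-BuOOH, CH2Cl2, 0 → 23 °C), which leaves the isolated allyl group alone, should give the syn epoxy alcohol F8. Buffered Dess–Martin oxidation (NaHCO3, CH2Cl2) returns the route to epoxy ketone 22.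

3. Step 13. What may go wrong: enolisation toward C7 and opening of the C7a–O1 bond in the epoxy ketone, followed by intramolecular attack of the liberated benzylic alkoxide on the epoxide, or slow displacement at C5. Fallback (methoxide opening moved to the alcohol oxidation level, where no enolate can form): the fallback sets out from enone 21 and passes through allylic alcohol F7 and epoxy alcohol F8 as described above. Treatment of F8 with NaOMe in MeOH at 60 °C should open the epoxide at C5, since C4 is neopentyl and Payne migration is excluded by the syn relationship of hydroxyl and epoxide, and give the methoxy diol F9. Selective oxidation of the less hindered C6 hydroxyl (TEMPO, PhI(OAc)2, CH2Cl2) should give hydroxy methoxy ketone 23, isolated in this variant. Mesylation (MsCl, Et3N, CH2Cl2, 0 °C) should give the mesylate F10, which eliminates under the same conditions to the target 24, where the route is rejoined.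

**Further compounds**
F1 | step 10 | (3R,4R,5S)-5-(3,4-dimethoxyphenyl)-4-methyl-3-[2-(2-methyl-1,3-dioxolan-2-yl)ethyl]dihydrofuran-2(3H)-one | CC1(CC[C@H]2C(=O)O[C@H](c3ccc(OC)c(OC)c3)[C@@H]2C)OCCO1
F2 | step 10 | (3R,4R,5S)-3-allyl-5-(3,4-dimethoxyphenyl)-4-methyl-3-[2-(2-methyl-1,3-dioxolan-2-yl)ethyl]dihydrofuran-2(3H)-one (allyl trans to methyl) | C=CC[C@@]1(CCC2(C)OCCO2)C(=O)O[C@H](c2ccc(OC)c(OC)c2)[C@@H]1C
F3 | step 10 | 3-allyl-5-(3,4-dimethoxyphenyl)-4-methyl-3-[2-(2-methyl-1,3-dioxolan-2-yl)ethyl]tetrahydrofuran-2-ol (anomers) | C=CC[C@@]1(CCC2(C)OCCO2)C(O)O[C@H](c2ccc(OC)c(OC)c2)[C@@H]1C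
F4 | step 10 | 3-allyl-5-(3,4-dimethoxyphenyl)-4-methyl-3-(3-oxobutyl)tetrahydrofuran-2-ol (anomers) | C=CC[C@@]1(CCC(C)=O)C(O)O[C@H](c2ccc(OC)c(OC)c2)[C@@H]1C
F5 | step 10 | 4-allyl-4-[(1S,2R)-1-(3,4-dimethoxyphenyl)-1-hydroxypropan-2-yl]cyclohex-2-en-1-one | C=CC[C@@]1(C=CC(=O)CC1)[C@@H](C)[C@H](O)c1ccc(OC)c(OC)c1
F6 | step 10 | (2S,3R,3aR,7aS)-3a-allyl-2-(3,4-dimethoxyphenyl)-3-methylhexahydrobenzofuran-6(2H)-one (cis-fused) | C=CC[C@@]12CCC(=O)C[C@@H]1O[C@H](c1ccc(OC)c(OC)c1)[C@@H]2C
F7 | step 12 | 3a-allyl-2-(3,4-dimethoxyphenyl)-3-methyl-2,3,3a,6,7,7a-hexahydrobenzofuran-6-ol (ring configuration as in 21, C6 unassigned) | C=CC[C@@]12C=CC(O)C[C@@H]1O[C@H](c1ccc(OC)c(OC)c1)[C@@H]2C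
F8 | step 12 | 3a-allyl-2-(3,4-dimethoxyphenyl)-4,5-epoxy-3-methyloctahydrobenzofuran-6-ol (epoxide syn to hydroxyl) | C=CC[C@@]12C3OC3C(O)C[C@@H]1O[C@H](c1ccc(OC)c(OC)c1)[C@@H]2C
F9 | step 13 | 3a-allyl-2-(3,4-dimethoxyphenyl)-5-methoxy-3-methyloctahydrobenzofuran-4,6-diol (C4–C6 unassigned) | C=CC[C@@]12C(O)C(OC)C(O)C[C@@H]1O[C@H](c1ccc(OC)c(OC)c1)[C@@H]2C
F10 | step 13 | 3a-allyl-2-(3,4-dimethoxyphenyl)-5-methoxy-3-methyl-6-oxooctahydrobenzofuran-4-yl methanesulfonate | C=CC[C@@]12C(OS(C)(=O)=O)C(OC)C(=O)C[C@@H]1O[C@H](c1ccc(OC)c(OC)c1)[C@@H]2C
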